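The earlier runs and the new flask stem from a simulated flask with constants of no real substance; scatter was added.

Monomer is conserved: the charge stands as free monomer, as monomer in chains, or as a shortfall that neither reading shows.

the same everywhere: initiator 15 mM
- Sunday's: free monomer 0.091 M; protic impurity 0.060 M; run made earlier
- Wednesday's: free monomer 0.26 M; protic impurity 0.060 M; run made earlier
- south-west: free monomer 0.30 M; protic impurity 0.0600 M; time 25 min
- south: free monomer 0.15 M; protic impurity 0.0600 M; time 25 min

- Sunday's (time / min: monomer in chains / %, free monomer / %): 3.00: 17.6, 66.0; 6.00: 19.6, 53.3; 10.0: 23.4, 40.9; 12.0: 23.9, 37.1
- Wednesday's (time / min: monomer in chains / %, free monomer / %): 1.00: 8.7, 87.9; 2.50: 7.9, 79.2; 5.00: 9.6, 71.4; 12.0: 17.0, 61.4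

(standard deviation of a reading: 1 percentage point)

* which of the two ends with the longer chains by the average number of monomer units in a chain (chains begun, living or dead) ("neither" if they lie within 10%) (south-west / south / neither)
* average number of monomer units in a chain (chains begun, living or dead) at the end, south-west
* average number of monomer units in a chain (chains begun, living or dead) at the end, south

- the average divides the monomer in chains by the number of chains begun, living and dead together
- the earlier runs do not show the number of chains; that part of a forecast is a guess

Where does the shortfall go? In Wednesday's run it reads 0.0494 M at 5.00 min and 0.0562 M at 12.0 min, against 0.060 M of protic impurity charged. So one monomer is booked per protic impurity, at the start for simplicity. Sunday's first reading shows 16.0 mM in chains against 15 mM of initiator, so one unit is booked per initiator. That leaves a growable monomer A, the charge minus both: 0.225 M in south-west and 0.0750 M in south.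

How fast does A enter chains? Wednesday's last two readings give 0.0159 min⁻¹ for the growth constant g, the gain in chains per minute over the mean free monomer, a pseudo-first-order constant. If growth alone then consumes A, the average length is n = 1 + (A/c)(1 − exp(−gt)), with c the initiator charge, taken as chains begun, which is a guess.

Which flask is longer? This reckoning gives both flasks the same c, g and t, so both carry the factor 0.328. The rule then gives 5.93 units in south-west and 2.64 in south, so south-west is longer by a ratio of 2.25, beyond the 10% margin.

The forecast says south-west, with 5 and 2.5 units, on its own reading of growth, “first-order in monomer at about 0.012 min⁻¹”, which differs from g here.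

The flask gives south-west, with 5.60 units in south-west and 2.78 in south.

    protic impurity + free monomer → quenched substrate (k = 0.0220 M⁻¹ s⁻¹)
    free monomer + living end → monomer in chains + living end, rate k2*[living end]*[free monomer] (k = 0.0160 M⁻¹ s⁻¹)
    free monomer + initiator → living end + monomer in chains (k = 0.170 M⁻¹ s⁻¹)

South-west holds 20.0% of its free monomer charge as quenched substrate at 25.0 min, beside 0.0150 M of living end. The south-west flask charged with 0.025 M of initiator has 0.0250 M of living end, so g scales to 0.0265 min⁻¹. The rule then gives 5.17 units, and that flask stands at 4.95.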